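**Strategy.** The seven-membered ring (C1–C7 of the tricyclo[5.4.0.0^{2,8}]undecane skeleton) is reached by one-carbon enlargement of a six-membered ring in a nor-tricycle that already holds the cyclobutane and ring A. Conjugate methylation of the ring B enone creates the C6 gem-dimethyl group and, because C2 is quaternary, delivers the C3 silyl enol ether regiospecifically. Cyclopropanation gives a silyloxycyclopropane fused to ring B; FeCl3 cleavage of its internal bond inserts C4 between C3 and C5 and leaves the C3 ketone/C4=C5 enone that serves the 3,5-dioxygenation. The nor-tricycle comes from an enantioselective quinone Diels–Alder adduct closed to the cyclobutane by enolate alkylation.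

Key step: step 10

Assumption: the oxazaborolidinium of step 2 and the bisphosphine of step 12 are used as whichever antipode gives the stated configuration (the sense shown follows the usual facial models and is not established for these substrates); in the Why lines "target locants" means tricyclo[5.4.0.0^{2,8}]undecane numbering with C11 = ring carbonyl, C3 = tiglate carbon, C5 = angelate carbon.

**Step 1**
Reactants: 1 but-3-en-2-one
Product: 2 2-[tri(propan-2-yl)silyloxy]buta-1,3-diene
Conditions: i-Pr3SiOTf, Et3N, Et2O, 0 °C to rt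
Reagents that add atoms: triisopropylsilyl triflate, CC(C)[Si](C(C)C)(C(C)C)OS(=O)(=O)C(F)(F)F
Why: Soft enolisation with O-silylation (silyl dienol ether formation): the triflate activates the carbonyl and Et3N removes a methyl proton, giving the 2-silyloxydiene; no stereocentre.

**Step 2**
Reactants: 2 2-[tri(propan-2-yl)silyloxy]buta-1,3-diene; 3 2,5-dimethyl-1,4-benzoquinone
Product: 4 (4aS,8aR)-2,4a-dimethyl-6-[tri(propan-2-yl)silyloxy]-4a,5,8,8a-tetrahydronaphthalene-1,4-dione
Conditions: (R)-proline-derived o-tolyl-oxazaborolidine (20 mol %), HNTf2 (16 mol %), CH2Cl2, −78 °C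
Reagents that add atoms: none
Why: Catalytic enantioselective Diels–Alder reaction: the cationic oxazaborolidine binds one quinone carbonyl, the CH2 terminus next to the silyloxy carbon (largest HOMO coefficient) bonds to the methyl-bearing β-carbon, suprafacial addition gives the cis ring fusion, and the exposed face of the bound quinone should set C4a and C8a as (4aS,8aR).

**Step 3**
Reactants: 4 the Diels–Alder adduct
Product: 5 (4R,4aR,8aS)-4-hydroxy-3,8a-dimethyl-7-[tri(propan-2-yl)silyloxy]-4a,5,8,8a-tetrahydronaphthalen-1(4H)-one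
Conditions: NaBH4, CeCl3·7H2O, MeOH/CH2Cl2, −78 °C
Reagents that add atoms: none
Why: Luche 1,2-reduction: the C1 carbonyl of 4 (next to the ring-fusion CH, not to the quaternary carbon, and without β-alkyl donation) is the more electrophilic, and hydride should enter from the convex face of the cis-fused bicycle (the face of the angular H and CH3), placing the new hydroxyl cis to ring A.

**Step 4**
Reactants: 5 the hydroxy silyl enol ether
Product: 6 (4R,4aR,8aS)-4-hydroxy-3,8a-dimethyl-4a,8a-dihydronaphthalene-1,7(4H,8H)-dione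
Conditions: Pd(OAc)2 (1.05 equiv), MeCN, 40 °C
Reagents that add atoms: none
Why: Saegusa–Ito oxidation: divalent palladium exchanges with silicon at C6 of the enol ether and β-hydride elimination is possible only toward C5, so a single ring A enone forms; no stereocentre is touched.

**Step 5**
Reactants: 6 the hydroxy bis-enone
Product: 7 (4S,4aR,8aS)-4-bromo-3,8a-dimethyl-4a,8a-dihydronaphthalene-1,7(4H,8H)-dione
Conditions: CBr4, PPh3, CH2Cl2, −20 °C
Reagents that add atoms: carbon tetrabromide, BrC(Br)(Br)Br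
Why: Appel reaction: bromide displaces the alkoxyphosphonium by SN2 with inversion at C4, so the hydroxyl that was cis to ring A becomes a bromide cis to the angular H and CH3, the arrangement required for backside attack in step 6.

**Step 6**
Reactants: 7 the allylic bromide
Product: 8 (1S,2R,6S,7R)-2,5-dimethyltricyclo[4.4.0.0^{2,7}]deca-4,9-diene-3,8-dione
Conditions: LiN(SiMe3)2 (1.1 equiv), THF, −78 °C; DMPU, −78 to 0 °C
Reagents that add atoms: none
Why: Intramolecular enolate alkylation (4-exo-tet): the amide removes the only kinetically accessible α'-protons (C8–H of the ring A enone; ring B has none), and in the cis-fused conformer with C8 axial on ring B the enolate displaces the pseudo-equatorial allylic bromide with inversion, forming the C1–C7 bond of the target; the cis ring fusion fixes all four cyclobutane centres.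

**Step 7**
Reactants: 8 the tricyclic bis-enone
Product: 9 (1S,2R,6S,7R,10R)-2,5,10-trimethyltricyclo[4.4.0.0^{2,7}]dec-4-ene-3,8-dione
Conditions: Me2CuLi (1.2 equiv), Et2O, −78 °C; aq NH4Cl
Reagents that add atoms: lithium dimethylcuprate, [Li+].C[Cu-]C
Why: Cuprate conjugate addition: the β-unsubstituted ring A enone reacts at −78 °C whereas the β,β-disubstituted ring B enone should not without Me3SiCl; methyl adds to C10 from the face anti to the C2 methyl group (this centre is erased in step 11).

**Step 8**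
Reactants: 9 the ring A ketone/ring B enone
Product: 10 (1S,2R,6S,7R,10R)-2,5,5,10-tetramethyl-3-(trimethylsilyloxy)tricyclo[4.4.0.0^{2,7}]dec-3-en-8-one
Conditions: Me2CuLi (3 equiv), Me3SiCl (5 equiv), THF, −78 to −30 °C; Et3N, cold aq NaHCO3
Reagents that add atoms: lithium dimethylcuprate, [Li+].C[Cu-]C; chlorotrimethylsilane, C[Si](C)(C)Cl
Why: Me3SiCl-accelerated cuprate conjugate addition with enolate trapping: methyl adds to C5 (the future gem-dimethyl carbon C6) and the enolate is silylated in place, so the C3=C4 enol ether is regiodefined (C2 is quaternary); no new stereocentre.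

**Step 9**
Reactants: 10 the silyl enol ether
Product: 11 2,5,5,10-tetramethyl-3-(trimethylsilyloxy)-3,4-methanotricyclo[4.4.0.0^{2,7}]decan-8-one (cyclopropane fused across C3–C4 of 10)
Conditions: Et2Zn, CH2I2, CH2Cl2, 0 °C to rt
Reagents that add atoms: diiodomethane, ICI
Why: Simmons–Smith cyclopropanation (Furukawa reagent): the electron-rich silyl enol ether is cyclopropanated while the ketone is inert; the two new centres are cis-fused by necessity, may form on either face, and are erased in step 10.

**Step 10**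
Reactants: 11 the silyloxycyclopropane
Product: 13 (1R,2R,7S,8S,9R)-2,6,6,9-tetramethyltricyclo[5.4.0.0^{2,8}]undec-4-ene-3,11-dione, via 5-chloro ketone 12 (not isolated)
Conditions: FeCl3 (2.5 equiv), DMF, 0 °C to rt; then NaOAc, MeOH, reflux
Reagents that add atoms: none
Why: FeCl3 exchanges with the silyl ether to give a trivalent-iron cyclopropanolate whose homolysis and β-scission break the internal C3–C5 bond (target locants) shared by the three- and six-membered rings, giving the C3 ketone and a secondary C5 radical that takes chlorine from a second FeCl3; NaOAc then eliminates HCl (E1cB) to the C4=C5 enone. The closest known reaction type is the FeCl3-mediated one-carbon ring enlargement of 1-silyloxybicyclo[n.1.0]alkanes to cycloalk-2-enones (Ito–Saegusa). No ring is closed by a new bond: the seven-membered ring C1–C7 arises when the zero-atom bridge of the bicyclo[4.1.0]heptane unit is broken, so the six-membered ring gains C4 as a member. No stereocentre is created (the cyclopropane centres and the transient C5 chloride are erased) and C1, C2, C7, C8 are untouched. The step needs cleavage of the internal rather than the external cyclopropane bond, secured because internal cleavage gives a secondary ring radical instead of a primary one; it needs the cyclopropane between C3 and C5, which step 8 fixed because C2 is quaternary; the C11 ketone carries no silyloxycyclopropane and stays inert.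

**Step 11**
Reactants: 13 the cycloheptenone with saturated ring A
Product: 14 (1R,2R,7S,8R)-2,6,6,9-tetramethyltricyclo[5.4.0.0^{2,8}]undeca-4,9-diene-3,11-dione
Conditions: 2-iodoxybenzoic acid (IBX, 2.5 equiv), DMSO/fluorobenzene, 75 °C
Reagents that add atoms: none
Why: IBX dehydrogenation of a ketone to an enone: only the C11 ketone has an enolisable α-CH2 (C10) with a β-hydrogen (C9), whereas C3 is flanked by the quaternary C2 and a vinyl carbon, so unsaturation enters ring A only and the C9 centre is removed.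

**Step 12**
Reactants: 14 the dienedione
Product: 16 (1R,2R,5R,7S,8R)-5-hydroxy-2,6,6,9-tetramethyltricyclo[5.4.0.0^{2,8}]undec-9-ene-3,11-dione, via 5-boryl ketone 15 (not isolated)
Conditions: CuCl (5 mol %), NaOt-Bu (10 mol %), (R,R)-QuinoxP* (6 mol %), B2pin2, MeOH, THF, rt; then NaBO3·4H2O, THF/H2O, rt
Reagents that add atoms: sodium perborate, [Na+].[O-]OB(O)O
Why: Copper-catalysed asymmetric conjugate borylation followed by C–B oxidation with retention: the borylcopper adds to the disubstituted C4=C5 enone (the β,β-disubstituted ring A enone is far slower) and, because the C3–C6 bridge lies in a local mirror plane, the chiral ligand rather than the substrate should select the face syn to C8, setting C5 as R.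

**Step 13**
Reactants: 16 the β-hydroxy ketone
Product: 17 (1R,2R,3R,5R,7S,8R)-3-hydroxy-2,6,6,9-tetramethyl-11-oxotricyclo[5.4.0.0^{2,8}]undec-9-en-5-yl acetate
Conditions: MeCHO (6 equiv), SmI2 (30 mol %), THF, −10 °C
Reagents that add atoms: acetaldehyde, CC=O
Why: Evans–Tishchenko reduction: the samarium-bound hemiacetal on the C5 oxygen delivers hydride intramolecularly to C3 on its own face, so the new C3 hydroxyl is trans (1,3-anti) to the C5 oxygen (3R) and the two oxygens emerge differentiated (acetate at C5, free hydroxyl at C3); the ring A enone cannot take part.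

**Step 14**
Reactants: 17 the hydroxy acetate
Product: 18 (1R,2R,3R,5R,7S,8R)-5-acetoxy-2,6,6,9-tetramethyl-11-oxotricyclo[5.4.0.0^{2,8}]undec-9-en-3-yl (E)-2-methylbut-2-enoate
Conditions: (E)-2-methylbut-2-enoyl chloride, pyridine, DMAP, CH2Cl2, 0 °C to rt
Reagents that add atoms: tigloyl chloride, ClC(=O)/C(C)=C/C
Why: DMAP-catalysed acylation of the only free hydroxyl with the configurationally stable (E)-acid chloride; no stereocentre changes.

**Step 15**
Reactants: 18 the acetate tiglate
Product: 19 (1R,2R,3R,5R,7S,8R)-5-hydroxy-2,6,6,9-tetramethyl-11-oxotricyclo[5.4.0.0^{2,8}]undec-9-en-3-yl (E)-2-methylbut-2-enoate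
Conditions: Mg(OMe)2, MeOH, 0 °C to rt
Reagents that add atoms: none
Why: Chemoselective transesterification: magnesium-bound methoxide should cleave the unconjugated acetate much faster than the α-branched, conjugated tiglate; no stereocentre changes.

**Step 16**
Reactants: 19 the hydroxy tiglate
Product: 20 (1R,2R,3R,5R,7S,8R)-2,6,6,9-tetramethyl-3-[(E)-2-methylbut-2-enoyloxy]-11-oxotricyclo[5.4.0.0^{2,8}]undec-9-en-5-yl (Z)-2-methylbut-2-enoate (CNP0236543.4)
Conditions: angelic acid, 2,4,6-trichlorobenzoyl chloride, Et3N, toluene, rt; then 19, 80 °C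
Reagents that add atoms: angelic acid, C/C=C(/C)C(=O)O
Why: Yamaguchi esterification: the mixed anhydride acylates the hindered C5 hydroxyl under DMAP-free conditions chosen to avoid Z-to-E isomerisation of the angelate; no stereocentre changes.

**Compound list**

1 | but-3-en-2-one | CC(=O)C=C | starting material
2 | 2-[tri(propan-2-yl)silyloxy]buta-1,3-diene | C=CC(=C)O[Si](C(C)C)(C(C)C)C(C)C | intermediate
3 | 2,5-dimethyl-1,4-benzoquinone | CC1=CC(=O)C(C)=CC1=O | starting material
4 | (4aS,8aR)-2,4a-dimethyl-6-[tri(propan-2-yl)silyloxy]-4a,5,8,8a-tetrahydronaphthalene-1,4-dione (cis-fused) | O=C1C=C(C)C(=O)[C@@H]2CC=C(O[Si](C(C)C)(C(C)C)C(C)C)C[C@]12C | intermediate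
5 | (4R,4aR,8aS)-4-hydroxy-3,8a-dimethyl-7-[tri(propan-2-yl)silyloxy]-4a,5,8,8a-tetrahydronaphthalen-1(4H)-one (OH trans to 4a-H) | O=C1C=C(C)[C@H](O)[C@@H]2CC=C(O[Si](C(C)C)(C(C)C)C(C)C)C[C@]12C | intermediate
6 | (4R,4aR,8aS)-4-hydroxy-3,8a-dimethyl-4a,8a-dihydronaphthalene-1,7(4H,8H)-dione | O=C1C=C(C)[C@H](O)[C@@H]2C=CC(=O)C[C@]12C | intermediate
7 | (4S,4aR,8aS)-4-bromo-3,8a-dimethyl-4a,8a-dihydronaphthalene-1,7(4H,8H)-dione (Br cis to 4a-H and 8a-CH3) | O=C1C=C(C)[C@@H](Br)[C@@H]2C=CC(=O)C[C@]12C | intermediate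
8 | (1S,2R,6S,7R)-2,5-dimethyltricyclo[4.4.0.0^{2,7}]deca-4,9-diene-3,8-dione | O=C1C=C(C)[C@H]2[C@@H]3C=CC(=O)[C@H]2[C@]13C | intermediate
9 | (1S,2R,6S,7R,10R)-2,5,10-trimethyltricyclo[4.4.0.0^{2,7}]dec-4-ene-3,8-dione | O=C1C=C(C)[C@H]2[C@@H]3[C@H](C)CC(=O)[C@H]2[C@]13C | intermediate
10 | (1S,2R,6S,7R,10R)-2,5,5,10-tetramethyl-3-(trimethylsilyloxy)tricyclo[4.4.0.0^{2,7}]dec-3-en-8-one | C[Si](C)(C)OC1=CC(C)(C)[C@H]2[C@@H]3[C@H](C)CC(=O)[C@H]2[C@]13C | intermediate
11 | 2,5,5,10-tetramethyl-3-(trimethylsilyloxy)-3,4-methanotricyclo[4.4.0.0^{2,7}]decan-8-one (core as in 10; CH2 drawn on the face of C1, either face serves) | C[Si](C)(C)O[C@@]14C[C@H]4C(C)(C)[C@H]2[C@@H]3[C@H](C)CC(=O)[C@H]2[C@]13C | intermediate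
12 | 5-chloro-2,6,6,9-tetramethyltricyclo[5.4.0.0^{2,8}]undecane-3,11-dione (core and C9 as in 13; C5 epimers, one drawn) | O=C1C[C@@H](Cl)C(C)(C)[C@H]2[C@@H]3[C@H](C)CC(=O)[C@H]2[C@]13C | intermediate (not isolated)
13 | (1R,2R,7S,8S,9R)-2,6,6,9-tetramethyltricyclo[5.4.0.0^{2,8}]undec-4-ene-3,11-dione | O=C1C=CC(C)(C)[C@H]2[C@@H]3[C@H](C)CC(=O)[C@H]2[C@]13C | intermediate
14 | (1R,2R,7S,8R)-2,6,6,9-tetramethyltricyclo[5.4.0.0^{2,8}]undeca-4,9-diene-3,11-dione | O=C1C=CC(C)(C)[C@H]2[C@@H]3C(C)=CC(=O)[C@H]2[C@]13C | intermediate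
15 | (1R,2R,5R,7S,8R)-2,6,6,9-tetramethyl-5-(4,4,5,5-tetramethyl-1,3,2-dioxaborolan-2-yl)tricyclo[5.4.0.0^{2,8}]undec-9-ene-3,11-dione | O=C1C[C@@H](B2OC(C)(C)C(C)(C)O2)C(C)(C)[C@H]3[C@@H]4C(C)=CC(=O)[C@H]3[C@]14C | intermediate (not isolated)
16 | (1R,2R,5R,7S,8R)-5-hydroxy-2,6,6,9-tetramethyltricyclo[5.4.0.0^{2,8}]undec-9-ene-3,11-dione | O=C1C[C@@H](O)C(C)(C)[C@H]2[C@@H]3C(C)=CC(=O)[C@H]2[C@]13C | intermediate
17 | (1R,2R,3R,5R,7S,8R)-3-hydroxy-2,6,6,9-tetramethyl-11-oxotricyclo[5.4.0.0^{2,8}]undec-9-en-5-yl acetate | CC(=O)O[C@@H]1C[C@@H](O)[C@@]2(C)[C@@H]3C(=O)C=C(C)[C@H]2[C@@H]3C1(C)C | intermediate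
18 | (1R,2R,3R,5R,7S,8R)-5-acetoxy-2,6,6,9-tetramethyl-11-oxotricyclo[5.4.0.0^{2,8}]undec-9-en-3-yl (E)-2-methylbut-2-enoate | CC(=O)O[C@@H]1C[C@@H](OC(=O)/C(C)=C/C)[C@@]2(C)[C@@H]3C(=O)C=C(C)[C@H]2[C@@H]3C1(C)C | intermediate
19 | (1R,2R,3R,5R,7S,8R)-5-hydroxy-2,6,6,9-tetramethyl-11-oxotricyclo[5.4.0.0^{2,8}]undec-9-en-3-yl (E)-2-methylbut-2-enoate | O[C@@H]1C[C@@H](OC(=O)/C(C)=C/C)[C@@]2(C)[C@@H]3C(=O)C=C(C)[C@H]2[C@@H]3C1(C)C | intermediate
20 | (1R,2R,3R,5R,7S,8R)-2,6,6,9-tetramethyl-3-[(E)-2-methylbut-2-enoyloxy]-11-oxotricyclo[5.4.0.0^{2,8}]undec-9-en-5-yl (Z)-2-methylbut-2-enoate | C/C=C(/C)C(=O)O[C@@H]1C[C@@H](OC(=O)/C(C)=C/C)[C@@]2(C)[C@@H]3C(=O)C=C(C)[C@H]2[C@@H]3C1(C)C | target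

**Total step count:** 16. **Longest linear sequence:** 16 steps (1 to 20).

**Steps most likely to fail**

Step 6 (cyclobutane closure). The ring A enolate may add across the ring to the ring B enone, or the allylic bromide may lose HBr, instead of closing the four-membered ring. The fallback masks the ring B carbonyl; it sets out from 5 and comes back at 8. Luche reduction of 5 (NaBH4, CeCl3) should give the cis-enediol F1, and Pd(OAc)2 then gives the ring A enone diol F2. One equivalent of CBr4/PPh3 should convert the less hindered hydroxyl (the one not next to the quaternary carbon) into the inverted bromo alcohol F3, and Me3SiCl/imidazole gives the silyl ether F4. LiN(SiMe3)2 then closes the cyclobutane to the tricyclic silyl ether F5 with no Michael acceptor in ring B. Acidic work-up frees the allylic alcohol F6, and MnO2 oxidises it to 8.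

Step 12 (C5 oxygenation). Facial selectivity may be poor because the substrate itself hardly distinguishes the two faces of C4=C5, and addition at the neopentyl β-carbon may be sluggish. The fallback uses silicon as a hydroxyl surrogate under rhodium control; it sets out from 14 and comes back at 16. Conjugate addition of PhMe2Si–Bpin catalysed by Rh(acac)(C2H4)2/BINAP (Et3N, dioxane/H2O) should give the β-silyl ketone F10. Fleming–Tamao oxidation (KBr, AcOOH, NaOAc, AcOH) then gives 16 with retention.

Step 10 (ring enlargement). The external rather than the internal cyclopropane bond may cleave (giving an α-methyl ketone), or the hindered enol ether may resist cyclopropanation in step 9. The fallback is a diazoalkane homologation; it sets out from 10 and comes back at 14. Methanolysis of 10 (K2CO3, MeOH) gives the diketone F7, and IBX dehydrogenates ring A only, giving the enone ketone F8. Me3SiCHN2/BF3·OEt2 followed by protodesilylation should homologate the saturated C3 ketone with migration of the CH2 carbon rather than the quaternary C2, giving the cycloheptanone F9; the conjugated C11 carbonyl is the less reactive. A second IBX dehydrogenation introduces C4=C5 and gives 14.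

**Further compounds**

F1 | step 6 | (1R,4R,4aR,8aS)-3,8a-dimethyl-7-[tri(propan-2-yl)silyloxy]-1,4,4a,5,8,8a-hexahydronaphthalene-1,4-diol (hydroxyls cis; either C1 epimer serves) | O[C@@H]1C=C(C)[C@H](O)[C@@H]2CC=C(O[Si](C(C)C)(C(C)C)C(C)C)C[C@]12C
F2 | step 6 | (4aR,5R,8R,8aS)-5,8-dihydroxy-6,8a-dimethyl-4a,5,8,8a-tetrahydronaphthalen-2(1H)-one | O[C@@H]1C=C(C)[C@H](O)[C@@H]2C=CC(=O)C[C@]12C
F3 | step 6 | (4aR,5S,8R,8aS)-5-bromo-8-hydroxy-6,8a-dimethyl-4a,5,8,8a-tetrahydronaphthalen-2(1H)-one | O[C@@H]1C=C(C)[C@@H](Br)[C@@H]2C=CC(=O)C[C@]12C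
F4 | step 6 | (4aR,5S,8R,8aS)-5-bromo-6,8a-dimethyl-8-(trimethylsilyloxy)-4a,5,8,8a-tetrahydronaphthalen-2(1H)-one | C[Si](C)(C)O[C@@H]1C=C(C)[C@@H](Br)[C@@H]2C=CC(=O)C[C@]12C
F5 | step 6 | (1S,2R,3R,6S,7R)-2,5-dimethyl-3-(trimethylsilyloxy)tricyclo[4.4.0.0^{2,7}]deca-4,9-dien-8-one | C[Si](C)(C)O[C@@H]1C=C(C)[C@H]2[C@@H]3C=CC(=O)[C@H]2[C@]13C
F6 | step 6 | (1S,2R,3R,6S,7R)-3-hydroxy-2,5-dimethyltricyclo[4.4.0.0^{2,7}]deca-4,9-dien-8-one | O[C@@H]1C=C(C)[C@H]2[C@@H]3C=CC(=O)[C@H]2[C@]13C
F7 | step 10 | (1S,2R,6S,7R,10R)-2,5,5,10-tetramethyltricyclo[4.4.0.0^{2,7}]decane-3,8-dione | O=C1CC(C)(C)[C@H]2[C@@H]3[C@H](C)CC(=O)[C@H]2[C@]13C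
F8 | step 10 | (1R,2R,6S,7R)-2,5,5,10-tetramethyltricyclo[4.4.0.0^{2,7}]dec-9-ene-3,8-dione | O=C1CC(C)(C)[C@H]2[C@@H]3C(C)=CC(=O)[C@H]2[C@]13C
F9 | step 10 | (1R,2R,7S,8R)-2,6,6,9-tetramethyltricyclo[5.4.0.0^{2,8}]undec-9-ene-3,11-dione | O=C1CCC(C)(C)[C@H]2[C@@H]3C(C)=CC(=O)[C@H]2[C@]13C
F10 | step 12 | (1R,2R,5R,7S,8R)-5-[dimethyl(phenyl)silyl]-2,6,6,9-tetramethyltricyclo[5.4.0.0^{2,8}]undec-9-ene-3,11-dione | O=C1C[C@@H]([Si](C)(C)c2ccccc2)C(C)(C)[C@H]3[C@@H]4C(C)=CC(=O)[C@H]3[C@]14C
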